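**Remark on the chemistry.** The target has no stereocentre and no stereogenic double bond (C3=C4 is endocyclic), so it is achiral and the "single enantiomer" is the compound itself. Racemic 1 is therefore used; its one stereocentre is erased in the key step.

## Structural features

The target 9 is a 1H-isochromene (1H-2-benzopyran): a benzene ring (C4a, C5–C8, C8a) fused to a 2H-pyran ring made of O2, C1H2, C8a, C4a, C4H and C3. C6 and C7 carry methoxy groups, and C3 carries an exocyclic ketone whose other arm is a 2,4-dimethoxyphenyl ring, so the C3=C4 enol ether is also the enone double bond (an α-alkoxy enone). There is no stereocentre, so all the difficulty is constitutional. The fragile sites are the enol ether (acid, electrophiles), the C1 methylene (benzylic and α to oxygen, easily oxidised towards an isocoumarin or isochromenylium) and the two dimethoxyarenes (strong oxidants). The real difficulty is to build the oxygen heterocycle at exactly this oxidation level with the acyl group on the oxygen-bearing alkene carbon C3: polar closure of oxygen onto an acyl-alkyne favours the five-membered ring, and routes through an isochroman or isocoumarin need redox adjustment next to C1. The key step exploits the fact that O2–C1–C8a=C4a–C4=C3 is a 2H-pyran, the closed valence isomer of the 1-oxatriene O=C3–C4=C4a–C8a=C1H2, which is an o-quinodimethane. C1, C8a, C4a and C4 are the four carbons of the small ring of a benzocyclobutene, and because C3 bears a ketone the open form is a 1,2-dione whose inner carbonyl supplies O2; the precursor is thus an isomer of the target. In one sentence: the pyran ring is formed last by thermal electrocyclic opening of a 7-(arylglyoxyloyl)benzocyclobutene and oxa-6π closure of the resulting o-quinodimethane, which does not describe the ether-plus-aldol route.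

## Logic of the disconnections

**9 to 7 through 8.** The O2–C1 bond of 9 is cut in a retro-oxa-6π sense to give 8, and C1 is then joined to C4 in a retro-4π sense to give 7. The cut is made there because it removes the only heterocycle and turns the problem into a carbocyclic one whose four-membered ring is commercially available with the right methoxy pattern. The gain is large: 7 is an isomer of 9, so the enol ether, the enone and the oxidation level at C1 all arise without any reagent. The forward step demands that the acyl group of 7 rotate inward on ring opening (or that outward opening be reversible), that 8 be kept dilute, and that 7 be made and handled well below the opening temperature.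

**7 to 6.** The two C=O bonds of the 1,2-dione of 7 are removed to leave the C≡C bond of 6. Acyl-anion chemistry next to the acidic C7–H is thereby avoided, and an alkyne is inert to base and moderate heat. The demand on the forward step is an oxidant that works at or below room temperature and spares two dimethoxyarenes and the benzylic C–H bonds.

**6 to 4 and 5.** The C(sp)–C(aryl) bond is cut. This is the convergent point: all carbons of the southern arene arrive in one fragment. The forward coupling must run near room temperature so that the strained ring and the propargylic C–H of 4 are untouched.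

**4 to 3.** The terminal alkyne carbon is removed, leaving the aldehyde carbon of 3. A one-carbon homologation is needed that tolerates an α-aryl aldehyde under mild base.

**3 to 1.** The formyl group of 3 is traced back to the nitrile of 1, which is commercial and already holds C1, C8a, C4a and C4 of 9 with both methoxy groups in place. The forward reduction must stop at the aldehyde oxidation level.

## Other disconnections considered

Alternative 1: (the first that comes to mind) cut O2–C3 and C3=C4. The forward sequence would be etherification of 2-(hydroxymethyl)-4,5-dimethoxybenzaldehyde A1 with 2-bromo-1-(2,4-dimethoxyphenyl)ethan-1-one A2 to the phenacyl ether A3, then intramolecular aldol condensation onto the aldehyde and dehydration. The chosen plan is preferred on three grounds. A1 should sit largely in its cyclic hemiacetal form, so O-alkylation is ambiguous unless the aldehyde is masked, which adds steps. The base needed for the aldol step acts on an α-alkoxy ketone carrying a second acidic benzylic ether CH2. The ring is closed by a polar C–C bond formation followed by a separate dehydration, whereas the chosen route sets ring, enol ether and enone in one reagent-free isomerisation.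

Alternative 2: cut the C3–C4 and C3–O2 bonds so that C3 is a single inserted carbon. The forward key step would be a metal-carbene reaction of 2-diazo-1-(2,4-dimethoxyphenyl)ethan-1-one A5 with 5,6-dimethoxy-1,3-dihydro-2-benzofuran A4: oxonium ylide formation and [1,2]-Stevens shift would expand the five-membered ether to the 3-aroylisochroman A6. The chosen plan is preferred because A6 is one oxidation level too low. Its C3–C4 dehydrogenation needs α-functionalisation at a tertiary α-alkoxy carbon and elimination, in the presence of the oxidisable C1 methylene, which adds at least two steps. The ylide step itself competes with carbene C–H insertion into the four equivalent benzylic ether C–H bonds of A4.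

Alternative 3: cut O2–C3 alone. The forward key step would be 6-endo-dig cycloisomerisation of the hydroxy-ynone 3-[2-(hydroxymethyl)-4,5-dimethoxyphenyl]-1-(2,4-dimethoxyphenyl)prop-2-yn-1-one A7. The chosen plan is preferred on mechanistic grounds: C3 is the α-carbon of the ynone, so the closure asked for is anti-Michael. Both the polarisation of the ynone and the 5-exo-dig geometry direct oxygen to the β-carbon, which would give the five-membered (2Z)-2-(5,6-dimethoxy-2-benzofuran-1(3H)-ylidene)-1-(2,4-dimethoxyphenyl)ethan-1-one A8. A π-acid catalyst would have to override both biases at once.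

Key step: step 5

## Steps

Step 1
Reactants: 1 rac-3,4-dimethoxybicyclo[4.2.0]octa-1,3,5-triene-7-carbonitrile
Product: 3 rac-3,4-dimethoxybicyclo[4.2.0]octa-1,3,5-triene-7-carbaldehyde, via N-[bis(2-methylpropyl)alumanyl]-1-(3,4-dimethoxybicyclo[4.2.0]octa-1,3,5-trien-7-yl)methanimine 2 (not isolated)
Conditions: DIBAL-H (1.2 equiv), CH2Cl2, −78 °C; then aq. Rochelle salt, 0 °C to rt; product kept cold and used at once
Reagents that add atoms: water, O
Why: Partial reduction of a nitrile by DIBAL-H should stop at the N-aluminated aldimine 2, which is stable at −78 °C and is hydrolysed to the aldehyde only on work-up; the aryl ethers and the strained ring are inert to the hydride at this temperature.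

Step 2
Reactants: 3 rac-3,4-dimethoxybicyclo[4.2.0]octa-1,3,5-triene-7-carbaldehyde
Product: 4 rac-7-ethynyl-3,4-dimethoxybicyclo[4.2.0]octa-1,3,5-triene
Conditions: dimethyl (1-diazo-2-oxopropyl)phosphonate (1.3 equiv), K2CO3 (2 equiv), MeOH, 0 °C to rt
Reagents that add atoms: dimethyl (1-diazo-2-oxopropyl)phosphonate (Ohira–Bestmann reagent), CC(=O)C(=[N+]=[N-])P(=O)(OC)OC
Why: Seyferth–Gilbert homologation in its Ohira–Bestmann form: methanolysis of the reagent gives the diazomethylphosphonate anion, which olefinates the aldehyde, and loss of dinitrogen with a 1,2-hydrogen shift should give the terminal alkyne; enolisation of 3 is disfavoured because it would place an exocyclic double bond on the four-membered ring.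

Step 3
Reactants: 4 rac-7-ethynyl-3,4-dimethoxybicyclo[4.2.0]octa-1,3,5-triene; 5 1-iodo-2,4-dimethoxybenzene
Product: 6 rac-7-[(2,4-dimethoxyphenyl)ethynyl]-3,4-dimethoxybicyclo[4.2.0]octa-1,3,5-triene
Conditions: PdCl2(PPh3)2 (2 mol %), CuI (4 mol %), Et3N/THF 1:1 (degassed), rt to 40 °C
Reagents that add atoms: none
Why: Sonogashira coupling of a terminal alkyne with an aryl iodide; the iodide compensates for the electron-rich arene in oxidative addition, and the mild amine base and temperature should leave the propargylic C–H and the four-membered ring untouched.

Step 4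
Reactants: 6 rac-7-[(2,4-dimethoxyphenyl)ethynyl]-3,4-dimethoxybicyclo[4.2.0]octa-1,3,5-triene
Product: 7 rac-1-(3,4-dimethoxybicyclo[4.2.0]octa-1,3,5-trien-7-yl)-2-(2,4-dimethoxyphenyl)ethane-1,2-dione
Conditions: KMnO4 (3 equiv), NaHCO3, MgSO4, acetone/H2O, 0 °C to rt; work-up and storage in the dark below 30 °C
Reagents that add atoms: potassium permanganate, [K+].[O-][Mn](=O)(=O)=O
Why: Buffered permanganate oxidation of an internal alkyne to a 1,2-dione through a cyclic manganate ester; the near-neutral buffer should suppress C–C cleavage of the dione, and at room temperature the arenes, the benzylic C–H bonds and the four-membered ring are expected to survive.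

Step 5
Reactants: 7 rac-1-(3,4-dimethoxybicyclo[4.2.0]octa-1,3,5-trien-7-yl)-2-(2,4-dimethoxyphenyl)ethane-1,2-dione
Product: 9 (6,7-dimethoxy-1H-isochromen-3-yl)(2,4-dimethoxyphenyl)methanone, via (3Z)-1-(2,4-dimethoxyphenyl)-3-(3,4-dimethoxy-6-methylidenecyclohexa-2,4-dien-1-ylidene)propane-1,2-dione 8 (not isolated)
Conditions: toluene (0.01 M, degassed, BHT cat.), 110–140 °C, sealed tube, dark, base-washed glass
Reagents that add atoms: none
Why: Thermal conrotatory 4π-electrocyclic opening of the C7–C8 σ-bond of 7 gives the o-quinodimethane 8, whose s-cis 1-oxatriene (O=C–C=C–C=CH2) closes by a disrotatory oxa-6π-electrocyclisation that forms O2–C1 and restores the benzene ring, which makes the second event irreversible. The closest known reaction type is the thermal isomerisation of 1-acylbenzocyclobutenes to 3-substituted 1H-isochromenes. The one ring closed is the pyran, by a pericyclic closure through a six-atom array in which the inner carbonyl oxygen becomes O2 and its carbon becomes C3. No stereocentre is formed; the single stereocentre of 7 becomes the sp2 carbon C4, so racemic 7 should converge on achiral 9. The selectivity needed is torquoselectivity, inward rotation of the acyl group to give (Z)-8: an α-dicarbonyl substituent is a strong π-acceptor with a low-lying π*(C=O), the kind of group that favours inward rotation, and because benzocyclobutene opening is endothermic and reversible any (E)-o-quinodimethane should reclose to 7 and be recycled. Of the two carbonyls only the one attached to the former C7 can reach the methylene terminus through a six-membered array, so the aryl ketone is left as the exocyclic aroyl group. The symmetric 3,4-dimethoxy pattern removes any regiochemical question, and high dilution should suppress [4+2] dimerisation of 8. The step is an isomerisation with no reagent and no co-product.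

## Compound list

1 | rac-3,4-dimethoxybicyclo[4.2.0]octa-1,3,5-triene-7-carbonitrile | N#CC1Cc2cc(OC)c(OC)cc21 | starting material
2 | N-[bis(2-methylpropyl)alumanyl]-1-(3,4-dimethoxybicyclo[4.2.0]octa-1,3,5-trien-7-yl)methanimine (racemic) | CC(C)C[Al](CC(C)C)N=CC1Cc2cc(OC)c(OC)cc21 | intermediate (not isolated)
3 | rac-3,4-dimethoxybicyclo[4.2.0]octa-1,3,5-triene-7-carbaldehyde | O=CC1Cc2cc(OC)c(OC)cc21 | intermediate
4 | rac-7-ethynyl-3,4-dimethoxybicyclo[4.2.0]octa-1,3,5-triene | C#CC1Cc2cc(OC)c(OC)cc21 | intermediate
5 | 1-iodo-2,4-dimethoxybenzene | COc1ccc(I)c(OC)c1 | starting material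
6 | rac-7-[(2,4-dimethoxyphenyl)ethynyl]-3,4-dimethoxybicyclo[4.2.0]octa-1,3,5-triene | COc1ccc(C#CC2Cc3cc(OC)c(OC)cc32)c(OC)c1 | intermediate
7 | rac-1-(3,4-dimethoxybicyclo[4.2.0]octa-1,3,5-trien-7-yl)-2-(2,4-dimethoxyphenyl)ethane-1,2-dione | COc1ccc(C(=O)C(=O)C2Cc3cc(OC)c(OC)cc32)c(OC)c1 | intermediate
8 | (3Z)-1-(2,4-dimethoxyphenyl)-3-(3,4-dimethoxy-6-methylidenecyclohexa-2,4-dien-1-ylidene)propane-1,2-dione | COc1ccc(C(=O)C(=O)/C=C2/C=C(OC)C(OC)=CC2=C)c(OC)c1 | intermediate (not isolated)
9 | (6,7-dimethoxy-1H-isochromen-3-yl)(2,4-dimethoxyphenyl)methanone | COc1ccc(C(=O)C2=Cc3cc(OC)c(OC)cc3CO2)c(OC)c1 | target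

## Step count and least certain steps

Total step count: 5. Longest linear sequence: 5 steps (1 → 3 → 4 → 6 → 7 → 9); 5 is the only other building block.

**Step 5 (key step).** The most likely failure is bimolecular [4+2] or [4+4] dimerisation and oligomerisation of the o-quinodimethane. This would happen if outward rotation dominates and the oxa-6π closure is slow compared with intermolecular trapping, or if the dione decomposes at the temperature needed. The fallback sets out from 3 and returns at 9, and moves the aroyl C–C bond formation to after the ring synthesis. Aldehyde 3 is heated in dilute toluene at about 110 °C; a formyl group is the substituent with the strongest preference for inward rotation, and the same opening and oxa-6π closure should give 6,7-dimethoxy-1H-isochromene F1. The C3–H of this enol ether (the α-alkoxyvinyl position) is then removed with t-BuLi in THF at −78 to −20 °C. The vinyllithium is acylated with N,2,4-trimethoxy-N-methylbenzamide F2, prepared from 2,4-dimethoxybenzoyl chloride, N,O-dimethylhydroxylamine hydrochloride and triethylamine, to give 9 directly.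

**Step 4.** The most likely failure is over-oxidation: cleavage of the dione C–C bond to two carboxylic acids, or attack of permanganate on the electron-rich rings or the benzylic C–H bonds. The fallback sets out from 3 and returns at 7, and forms the bond between the two carbonyl carbons by umpolung instead of oxidising an alkyne. 2,4-Dimethoxybenzaldehyde and propane-1,3-dithiol (BF3·OEt2, CH2Cl2) give 2-(2,4-dimethoxyphenyl)-1,3-dithiane F3. Lithiation (n-BuLi, THF, −78 °C) and addition to 3 give (3,4-dimethoxybicyclo[4.2.0]octa-1,3,5-trien-7-yl)[2-(2,4-dimethoxyphenyl)-1,3-dithian-2-yl]methanol F4 as a diastereomer mixture. Dess–Martin oxidation gives (3,4-dimethoxybicyclo[4.2.0]octa-1,3,5-trien-7-yl)[2-(2,4-dimethoxyphenyl)-1,3-dithian-2-yl]methanone F5, and alkylative hydrolysis of the dithiane (MeI, CaCO3, aq. MeCN, 40 °C) gives 7.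

**Step 2.** The most likely failure is loss of the α-aryl aldehyde in methanolic carbonate before homologation, through enolisation, aldol self-condensation, hemiacetal formation or autoxidation. The fallback sets out from 3 and returns at 4 by a Corey–Fuchs sequence that avoids protic base. CBr4 and PPh3 (CH2Cl2, 0 °C) give rac-7-(2,2-dibromoethenyl)-3,4-dimethoxybicyclo[4.2.0]octa-1,3,5-triene F6; n-BuLi (2.1 equiv, THF, −78 °C) followed by water gives 4.

**Step 1.** The most likely failures are over-reduction to the primary amine, α-deprotonation of the benzylic nitrile (returning 1 on work-up), and enolisation or autoxidation of the aldehyde during hydrolysis of the iminoalane. The fallback sets out from 1 and returns at 3 by full reduction followed by re-oxidation. Hydrolysis (KOH, EtOH/H2O, 80 °C, then acid) gives rac-3,4-dimethoxybicyclo[4.2.0]octa-1,3,5-triene-7-carboxylic acid F7. Reduction with BH3·THF gives rac-(3,4-dimethoxybicyclo[4.2.0]octa-1,3,5-trien-7-yl)methanol F8, and Dess–Martin oxidation (CH2Cl2, 0 °C) gives 3.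

## Further compounds

F1 | step 5 | 6,7-dimethoxy-1H-isochromene | COc1cc2C=COCc2cc1OC
F2 | step 5 | N,2,4-trimethoxy-N-methylbenzamide | COc1ccc(C(=O)N(C)OC)c(OC)c1
F3 | step 4 | 2-(2,4-dimethoxyphenyl)-1,3-dithiane | COc1ccc(C2SCCCS2)c(OC)c1
F4 | step 4 | (3,4-dimethoxybicyclo[4.2.0]octa-1,3,5-trien-7-yl)[2-(2,4-dimethoxyphenyl)-1,3-dithian-2-yl]methanol (diastereomer mixture, racemic) | COc1ccc(C2(C(O)C3Cc4cc(OC)c(OC)cc43)SCCCS2)c(OC)c1
F5 | step 4 | (3,4-dimethoxybicyclo[4.2.0]octa-1,3,5-trien-7-yl)[2-(2,4-dimethoxyphenyl)-1,3-dithian-2-yl]methanone (racemic) | COc1ccc(C2(C(=O)C3Cc4cc(OC)c(OC)cc43)SCCCS2)c(OC)c1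
F6 | step 2 | rac-7-(2,2-dibromoethenyl)-3,4-dimethoxybicyclo[4.2.0]octa-1,3,5-triene | BrC(Br)=CC1Cc2cc(OC)c(OC)cc21
F7 | step 1 | rac-3,4-dimethoxybicyclo[4.2.0]octa-1,3,5-triene-7-carboxylic acid | OC(=O)C1Cc2cc(OC)c(OC)cc21
F8 | step 1 | rac-(3,4-dimethoxybicyclo[4.2.0]octa-1,3,5-trien-7-yl)methanol | OCC1Cc2cc(OC)c(OC)cc21
A1 | alternative 1 | 2-(hydroxymethyl)-4,5-dimethoxybenzaldehyde | COc1cc(CO)c(C=O)cc1OC
A2 | alternative 1 | 2-bromo-1-(2,4-dimethoxyphenyl)ethan-1-one | COc1ccc(C(=O)CBr)c(OC)c1
A3 | alternative 1 | 2-{[2-(2,4-dimethoxyphenyl)-2-oxoethoxy]methyl}-4,5-dimethoxybenzaldehyde | COc1ccc(C(=O)COCc2cc(OC)c(OC)cc2C=O)c(OC)c1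
A4 | alternative 2 | 5,6-dimethoxy-1,3-dihydro-2-benzofuran | COc1cc2COCc2cc1OC
A5 | alternative 2 | 2-diazo-1-(2,4-dimethoxyphenyl)ethan-1-one | COc1ccc(C(=O)C=[N+]=[N-])c(OC)c1
A6 | alternative 2 | rac-(6,7-dimethoxy-3,4-dihydro-1H-isochromen-3-yl)(2,4-dimethoxyphenyl)methanone | COc1ccc(C(=O)C2Cc3cc(OC)c(OC)cc3CO2)c(OC)c1
A7 | alternative 3 | 3-[2-(hydroxymethyl)-4,5-dimethoxyphenyl]-1-(2,4-dimethoxyphenyl)prop-2-yn-1-one | COc1ccc(C(=O)C#Cc2cc(OC)c(OC)cc2CO)c(OC)c1
A8 | alternative 3 | (2Z)-2-(5,6-dimethoxy-2-benzofuran-1(3H)-ylidene)-1-(2,4-dimethoxyphenyl)ethan-1-one | COc1ccc(C(=O)/C=C2\OCc3cc(OC)c(OC)cc32)c(OC)c1
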